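**Strategy.** Germacrane numbering is used (ring C1–C10; C4 is the methyl-bearing oxirane carbon, C5 the oxirane CH). The oxirane is cis-fused to the ten-membered ring (C3 and C6 on one side), so its C4–C5 bond is latent in a (Z)-trisubstituted cyclodecene. Everything rests on forging this bond by ring-closing metathesis: in one operation a C5 vinyl group and a C4 isopropenyl group of an open-chain seco-ester that already carries C6–C9 and the (Z)-C1=C10 olefin are joined, closing the carbocycle with the Z geometry the medium ring enforces. Hydroxyl-directed epoxidation from C6 then converts C4=C5 into the oxirane, and lactonisation, oxidation and acylation finish the target.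

Key step: step 14

Assumption: the drawn absolute configuration, (4R,5S,6S,7R,8S,9R) in germacrane numbering, is the target; C11–C13 are the lactone carbons, C14 the formyl carbon, C15 the C4 methyl, and C9′ the dioxolane CH of the glyceraldehyde unit that is later excised.

**Fragment A (C5–C7, C11–C13)**

Step 1
Reactants: 1 2-ethenyloxirane (racemic); 2 (4-methoxyphenyl)methanol
Product: 3 (2R)-2-[(4-methoxybenzyl)oxy]but-3-en-1-ol
Conditions: Pd2(dba)3·CHCl3 (1 mol %), N,N′-bis(2-diphenylphosphinobenzoyl)-trans-1,2-diaminocyclohexane (3 mol %, the enantiomer that delivers the R ether), Et3B (1 mol %), CH2Cl2, rt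
Reagents that add atoms: none
Why: Palladium-catalysed dynamic kinetic asymmetric allylic etherification (Tsuji–Trost type), in which the borane-bound alkoxide is delivered to the internal terminus of the equilibrating π-allyl complex, so the chiral ligand sets C6 from the racemic epoxide.

Step 2
Reactants: 3 (2R)-2-[(4-methoxybenzyl)oxy]but-3-en-1-ol
Product: 4 (2R)-2-[(4-methoxybenzyl)oxy]but-3-enal
Conditions: Dess–Martin periodinane, CH2Cl2, 0 °C; used at once without chromatography
Reagents that add atoms: none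
Why: Dess–Martin oxidation is fast and free of amine base, which should spare the labile α-alkoxy-β,γ-unsaturated aldehyde from epimerisation at C6 and from drift into conjugation.

Step 3
Reactants: 4 (2R)-2-[(4-methoxybenzyl)oxy]but-3-enal; 5 methyl prop-2-ynoate
Product: 7 methyl (4R)-3-hydroxy-4-[(4-methoxybenzyl)oxy]-2-methylidenehex-5-enoate (both C3 epimers), via methyl 2-(diisobutylalumanyl)prop-2-enoate 6 (not isolated)
Conditions: 5, i-Bu2AlH, N-methylmorpholine N-oxide, THF, 0 °C; then 4, 0 °C → rt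
Reagents that add atoms: none
Why: Vinylalumination (hydroalumination of the propiolate, then addition of the α-aluminoacrylate to the aldehyde) gives the Morita–Baylis–Hillman-type adduct without amine base; the new carbinol centre is erased in step 4 and needs no control.

Step 4
Reactants: 7 methyl (4R)-3-hydroxy-4-[(4-methoxybenzyl)oxy]-2-methylidenehex-5-enoate
Product: 8 methyl (2Z,4R)-2-(bromomethyl)-4-[(4-methoxybenzyl)oxy]hexa-2,5-dienoate
Conditions: NBS, Me2S, CH2Cl2, 0 °C → rt
Reagents that add atoms: N-bromosuccinimide, O=C1CCC(=O)N1Br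
Why: Corey–Kim-type activation of the alcohol as an alkoxysulfonium salt and SN2′ attack of bromide should give the rearranged primary allylic bromide with the ester trans to C6 (CH2Br cis to C6), the usual outcome for Baylis–Hillman adducts.

**Fragment C (C1–C4, C10, C14, C15)**

Step 5
Reactants: 9 4-methylpent-4-en-1-ol
Product: 10 4-methylpent-4-enal
Conditions: TEMPO (10 mol %), PhI(OAc)2, CH2Cl2, rt; the volatile aldehyde is carried on as a solution
Reagents that add atoms: none
Why: Oxoammonium-mediated oxidation of a primary alcohol stops at the aldehyde and leaves the 1,1-disubstituted olefin untouched.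

Step 6
Reactants: 10 4-methylpent-4-enal; 11 ethyl (triphenyl-λ5-phosphanylidene)acetate
Product: 13 ethyl (2Z)-2-iodo-6-methylhepta-2,6-dienoate, via ethyl iodo(triphenylphosphoranylidene)acetate 12 (not isolated)
Conditions: 11, NIS, CH2Cl2, −20 °C; then 10, −20 °C → rt
Reagents that add atoms: N-iodosuccinimide, O=C1CCC(=O)N1I
Why: Wittig olefination with the ylide iodinated in the flask; the stabilised ylide should place the alkyl chain trans to the ester and hence cis to iodine, which fixes the later C1=C10 geometry (C2 cis to C9).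

Step 7
Reactants: 13 ethyl (2Z)-2-iodo-6-methylhepta-2,6-dienoate
Product: 14 (2Z)-2-iodo-6-methylhepta-2,6-dien-1-ol
Conditions: i-Bu2AlH (2.2 equiv), CH2Cl2, −78 °C
Reagents that add atoms: none
Why: Hydride reduction of the enoate to the allylic alcohol (1,2-reduction) should leave the alkenyl iodide and its geometry intact at low temperature.

Step 8
Reactants: 14 (2Z)-2-iodo-6-methylhepta-2,6-dien-1-ol
Product: 15 tert-butyl{[(2Z)-2-iodo-6-methylhepta-2,6-dien-1-yl]oxy}dimethylsilane
Conditions: TBSCl, imidazole, DMF, rt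
Reagents that add atoms: tert-butyldimethylsilyl chloride, CC(C)(C)[Si](C)(C)Cl
Why: Standard silylation masks the future C14 aldehyde as a silyl ether that survives all steps up to the final fluoride treatment.

**Assembly and end game**

Step 9
Reactants: 8 methyl (2Z,4R)-2-(bromomethyl)-4-[(4-methoxybenzyl)oxy]hexa-2,5-dienoate; 16 (4R)-2,2-dimethyl-1,3-dioxolane-4-carbaldehyde
Product: 17 methyl (3R,4R)-3-{(S)-[(4R)-2,2-dimethyl-1,3-dioxolan-4-yl](hydroxy)methyl}-4-[(4-methoxybenzyl)oxy]-2-methylidenehex-5-enoate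
Conditions: indium powder, THF/H2O (1:1), rt
Reagents that add atoms: none
Why: Barbier-type indium allylation through a closed chair transition state, in which the CH2In-cis geometry of the allylindium should give the 7,8-syn adduct, the aldehyde should react on its Felkin–Anh face (C8–OH anti to the C9′ oxygen), and the allyl unit should react anti to the C6 ether oxygen with H6 eclipsing the olefin (allylic 1,3-strain), three preferences that reinforce each other for this R/R pair and set C7 and C8.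

Step 10
Reactants: 17 methyl (3R,4R)-3-{(S)-[(4R)-2,2-dimethyl-1,3-dioxolan-4-yl](hydroxy)methyl}-4-[(4-methoxybenzyl)oxy]-2-methylidenehex-5-enoate
Product: 18 methyl (3S,4R)-3-[(S)-{[tert-butyl(dimethyl)silyl]oxy}[(4R)-2,2-dimethyl-1,3-dioxolan-4-yl]methyl]-4-[(4-methoxybenzyl)oxy]-2-methylidenehex-5-enoate
Conditions: TBSOTf, 2,6-lutidine, CH2Cl2, −78 → 0 °C, directly after step 9
Reagents that add atoms: tert-butyldimethylsilyl trifluoromethanesulfonate, CC(C)(C)[Si](C)(C)OS(=O)(=O)C(F)(F)F
Why: Silyl triflate silylation of the hindered C8 hydroxyl blocks lactonisation onto C8 and provides the bulky, non-chelating group needed for step 12.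

Step 11
Reactants: 18 methyl (3S,4R)-3-[(S)-{[tert-butyl(dimethyl)silyl]oxy}[(4R)-2,2-dimethyl-1,3-dioxolan-4-yl]methyl]-4-[(4-methoxybenzyl)oxy]-2-methylidenehex-5-enoate
Product: 19 methyl (3S,4R)-3-[(1S)-1-{[tert-butyl(dimethyl)silyl]oxy}-2-oxoethyl]-4-[(4-methoxybenzyl)oxy]-2-methylidenehex-5-enoate
Conditions: H5IO6, EtOAc, rt
Reagents that add atoms: none
Why: Periodic acid hydrolyses the terminal acetonide and cleaves the liberated glycol in one pot (glycol cleavage), excising the C9′ control element and unveiling the C9 aldehyde while silyl and PMB ethers remain.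

Step 12
Reactants: 19 methyl (3S,4R)-3-[(1S)-1-{[tert-butyl(dimethyl)silyl]oxy}-2-oxoethyl]-4-[(4-methoxybenzyl)oxy]-2-methylidenehex-5-enoate; 15 tert-butyl{[(2Z)-2-iodo-6-methylhepta-2,6-dien-1-yl]oxy}dimethylsilane
Product: 20 methyl (3S,4R)-3-[(1S,2R,3Z)-1-{[tert-butyl(dimethyl)silyl]oxy}-3-({[tert-butyl(dimethyl)silyl]oxy}methyl)-2-hydroxy-7-methylocta-3,7-dien-1-yl]-4-[(4-methoxybenzyl)oxy]-2-methylidenehex-5-enoate
Conditions: CrCl2 (6 equiv), NiCl2 (1 mol %), DMSO, rt
Reagents that add atoms: none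
Why: Nozaki–Hiyama–Kishi coupling adds the alkenylchromium species to the aldehyde with retention of olefin geometry and tolerance of the esters; Felkin–Anh attack anti to the bulky C8 silyloxy group should set C9 anti to C8.

Step 13
Reactants: 20 methyl (3S,4R)-3-[(1S,2R,3Z)-1-{[tert-butyl(dimethyl)silyl]oxy}-3-({[tert-butyl(dimethyl)silyl]oxy}methyl)-2-hydroxy-7-methylocta-3,7-dien-1-yl]-4-[(4-methoxybenzyl)oxy]-2-methylidenehex-5-enoate
Product: 21 methyl (3S,4R)-3-[(1S,2R,3Z)-2-acetoxy-1-{[tert-butyl(dimethyl)silyl]oxy}-3-({[tert-butyl(dimethyl)silyl]oxy}methyl)-7-methylocta-3,7-dien-1-yl]-4-[(4-methoxybenzyl)oxy]-2-methylidenehex-5-enoate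
Conditions: Ac2O, DMAP, pyridine, CH2Cl2, rt
Reagents that add atoms: acetic anhydride, CC(=O)OC(C)=O
Why: DMAP-catalysed acylation installs the C9 acetate of the target, which also serves as the C9 protecting group.

Step 14
Reactants: 21 methyl (3S,4R)-3-[(1S,2R,3Z)-2-acetoxy-1-{[tert-butyl(dimethyl)silyl]oxy}-3-({[tert-butyl(dimethyl)silyl]oxy}methyl)-7-methylocta-3,7-dien-1-yl]-4-[(4-methoxybenzyl)oxy]-2-methylidenehex-5-enoate
Product: 22 methyl 9-acetoxy-8,14-bis{[tert-butyl(dimethyl)silyl]oxy}-6-[(4-methoxybenzyl)oxy]germacra-1(10)Z,4Z,11(13)-trien-12-oate (C6–C9 arranged as in 28)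
Conditions: second-generation Grubbs catalyst (15 mol %, in portions), 1,4-benzoquinone (30 mol %), PhMe (1 mM), 80 °C
Reagents that add atoms: none
Why: Ring-closing olefin metathesis: the ruthenium alkylidene loads on the monosubstituted C5 vinyl group, adds to the 1,1-disubstituted C4 olefin in a [2+2] step, and the metallacyclobutane collapses with loss of ethene to form the C4=C5 bond. The closest known reaction type is macrocyclising metathesis to trisubstituted medium-ring cycloalkenes, as applied to ten-membered germacrane-type carbocycles. The only ring closed is the ten-membered carbocycle C1–C10, formed end to end from the acyclic diene. No stereocentre is created; the new olefin is expected to be Z (C3 cis to C6), because an E olefin in a cyclodecadiene that already holds the cis C1=C10 bond is far more strained. The step needs chemoselectivity among five olefins and closure over oligomerisation: only the C5 vinyl group initiates readily, the acrylate and the trisubstituted C1=C10 olefin are poor partners, no smaller ring can form because the methacrylate is still absent, and the C1=C10 turn plus high dilution favour cyclisation.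

Step 15
Reactants: 22 methyl 9-acetoxy-8,14-bis{[tert-butyl(dimethyl)silyl]oxy}-6-[(4-methoxybenzyl)oxy]germacra-1(10)Z,4Z,11(13)-trien-12-oate
Product: 23 methyl 9-acetoxy-8,14-bis{[tert-butyl(dimethyl)silyl]oxy}-6-hydroxygermacra-1(10)Z,4Z,11(13)-trien-12-oate
Conditions: DDQ (1.2 equiv), CH2Cl2/pH 7 buffer, 0 °C
Reagents that add atoms: none
Why: Oxidative cleavage of the PMB ether by DDQ frees only the C6 hydroxyl, the directing group for step 16; silyl ethers, acetate and olefins should be inert.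

Step 16
Reactants: 23 methyl 9-acetoxy-8,14-bis{[tert-butyl(dimethyl)silyl]oxy}-6-hydroxygermacra-1(10)Z,4Z,11(13)-trien-12-oate
Product: 24 methyl 9-acetoxy-8,14-bis{[tert-butyl(dimethyl)silyl]oxy}-4,5-epoxy-6-hydroxygermacra-1(10)Z,11(13)-dien-12-oate (cis-oxirane; C4–C9 arranged as in 28)
Conditions: VO(acac)2 (10 mol %), t-BuOOH (1.5 equiv), CH2Cl2, 0 °C → rt
Reagents that add atoms: tert-butyl hydroperoxide, CC(C)(C)OO
Why: Hydroxyl-directed vanadium-catalysed epoxidation delivers oxygen from the C6-bound vanadium peroxide to the C4=C5 face on the side of the C6–O bond, which in medium-ring (Z)-allylic alcohols gives the cis (5,6-erythro) epoxy alcohol; the Z olefin thus becomes the (4R,5S) cis-oxirane, and the undirected C1=C10 and acrylate olefins should not react.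

Step 17
Reactants: 24 methyl 9-acetoxy-8,14-bis{[tert-butyl(dimethyl)silyl]oxy}-4,5-epoxy-6-hydroxygermacra-1(10)Z,11(13)-dien-12-oate
Product: 25 9-acetoxy-8,14-bis{[tert-butyl(dimethyl)silyl]oxy}-4,5-epoxygermacra-1(10)Z,11(13)-dien-12,6-olide (C4–C9 as in 28)
Conditions: DBU (0.3 equiv), 4 Å molecular sieves, PhMe, 40 °C
Reagents that add atoms: none
Why: Base-catalysed 5-exo-trig lactonisation of the γ-hydroxy ester gives the trans-fused α-methylene-γ-butyrolactone, its ring fusion being fixed by the C6 and C7 centres already present.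

Step 18
Reactants: 25 9-acetoxy-8,14-bis{[tert-butyl(dimethyl)silyl]oxy}-4,5-epoxygermacra-1(10)Z,11(13)-dien-12,6-olide
Product: 26 9-acetoxy-4,5-epoxy-8,14-dihydroxygermacra-1(10)Z,11(13)-dien-12,6-olide
Conditions: HF·pyridine, excess pyridine, THF, 0 °C → rt
Reagents that add atoms: none
Why: Buffered fluoride desilylation removes both silyl ethers under weakly acidic conditions that should avoid acetate migration; the trans-fused lactone prevents the C8 hydroxyl from reaching C5 of the oxirane.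

Step 19
Reactants: 26 9-acetoxy-4,5-epoxy-8,14-dihydroxygermacra-1(10)Z,11(13)-dien-12,6-olide
Product: 27 9-acetoxy-4,5-epoxy-8-hydroxy-14-oxogermacra-1(10)E,11(13)-dien-12,6-olide (C2 still cis to C9; only the descriptor changes)
Conditions: activated MnO2 (20 equiv), CH2Cl2, rt
Reagents that add atoms: none
Why: Manganese dioxide oxidises only the primary allylic C14 alcohol to the enal, leaving the non-allylic C8 hydroxyl; the chain-trans-to-CHO geometry is the stable one.

Step 20
Reactants: 27 9-acetoxy-4,5-epoxy-8-hydroxy-14-oxogermacra-1(10)E,11(13)-dien-12,6-olide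
Product: 28 (4R,5S,6S,7R,8S,9R)-9-acetoxy-4,5-epoxy-14-oxogermacra-1(10)E,11(13)-dien-12,6-olid-8-yl 2-methylprop-2-enoate (target)
Conditions: methacrylic anhydride, Et3N, DMAP (cat.), CH2Cl2, 0 °C → rt
Reagents that add atoms: methacrylic anhydride, C=C(C)C(=O)OC(=O)C(C)=C
Why: DMAP-catalysed acylation of the remaining C8 hydroxyl installs the methacrylate last, so that this olefin never meets the metathesis catalyst.

**Compound list**

1 | 2-ethenyloxirane (racemic) | C=CC1CO1 | starting material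
2 | (4-methoxyphenyl)methanol | COc1ccc(CO)cc1 | starting material
3 | (2R)-2-[(4-methoxybenzyl)oxy]but-3-en-1-ol | OC[C@H](OCc1ccc(OC)cc1)C=C | intermediate
4 | (2R)-2-[(4-methoxybenzyl)oxy]but-3-enal | O=C[C@H](OCc1ccc(OC)cc1)C=C | intermediate
5 | methyl prop-2-ynoate | C#CC(=O)OC | starting material
6 | methyl 2-(diisobutylalumanyl)prop-2-enoate | C=C(C(=O)OC)[Al](CC(C)C)CC(C)C | intermediate (not isolated)
7 | methyl (4R)-3-hydroxy-4-[(4-methoxybenzyl)oxy]-2-methylidenehex-5-enoate (C3 epimers) | C=C(C(=O)OC)C(O)[C@H](OCc1ccc(OC)cc1)C=C | intermediate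
8 | methyl (2Z,4R)-2-(bromomethyl)-4-[(4-methoxybenzyl)oxy]hexa-2,5-dienoate | BrC/C(C(=O)OC)=C\[C@H](OCc1ccc(OC)cc1)C=C | intermediate
9 | 4-methylpent-4-en-1-ol | C=C(C)CCCO | starting material
10 | 4-methylpent-4-enal | C=C(C)CCC=O | intermediate
11 | ethyl (triphenyl-λ5-phosphanylidene)acetate | CCOC(=O)C=P(c1ccccc1)(c1ccccc1)c1ccccc1 | starting material
12 | ethyl iodo(triphenyl-λ5-phosphanylidene)acetate | CCOC(=O)C(I)=P(c1ccccc1)(c1ccccc1)c1ccccc1 | intermediate (not isolated)
13 | ethyl (2Z)-2-iodo-6-methylhepta-2,6-dienoate | CCOC(=O)/C(I)=C/CCC(C)=C | intermediate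
14 | (2Z)-2-iodo-6-methylhepta-2,6-dien-1-ol | OC/C(I)=C/CCC(C)=C | intermediate
15 | tert-butyl{[(2Z)-2-iodo-6-methylhepta-2,6-dien-1-yl]oxy}dimethylsilane | CC(C)(C)[Si](C)(C)OC/C(I)=C/CCC(C)=C | intermediate
16 | (4R)-2,2-dimethyl-1,3-dioxolane-4-carbaldehyde | O=C[C@H]1COC(C)(C)O1 | starting material
17 | methyl (3R,4R)-3-{(S)-[(4R)-2,2-dimethyl-1,3-dioxolan-4-yl](hydroxy)methyl}-4-[(4-methoxybenzyl)oxy]-2-methylidenehex-5-enoate | C=C[C@@H](OCc1ccc(OC)cc1)[C@H](C(=C)C(=O)OC)[C@H](O)[C@H]1COC(C)(C)O1 | intermediate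
18 | methyl (3S,4R)-3-[(S)-{[tert-butyl(dimethyl)silyl]oxy}[(4R)-2,2-dimethyl-1,3-dioxolan-4-yl]methyl]-4-[(4-methoxybenzyl)oxy]-2-methylidenehex-5-enoate | C=C[C@@H](OCc1ccc(OC)cc1)[C@H](C(=C)C(=O)OC)[C@H](O[Si](C)(C)C(C)(C)C)[C@H]1COC(C)(C)O1 | intermediate
19 | methyl (3S,4R)-3-[(1S)-1-{[tert-butyl(dimethyl)silyl]oxy}-2-oxoethyl]-4-[(4-methoxybenzyl)oxy]-2-methylidenehex-5-enoate | C=C[C@@H](OCc1ccc(OC)cc1)[C@H](C(=C)C(=O)OC)[C@H](O[Si](C)(C)C(C)(C)C)C=O | intermediate
20 | methyl (3S,4R)-3-[(1S,2R,3Z)-1-{[tert-butyl(dimethyl)silyl]oxy}-3-({[tert-butyl(dimethyl)silyl]oxy}methyl)-2-hydroxy-7-methylocta-3,7-dien-1-yl]-4-[(4-methoxybenzyl)oxy]-2-methylidenehex-5-enoate | C=C[C@@H](OCc1ccc(OC)cc1)[C@H](C(=C)C(=O)OC)[C@H](O[Si](C)(C)C(C)(C)C)[C@H](O)/C(CO[Si](C)(C)C(C)(C)C)=C\CCC(C)=C | intermediate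
21 | methyl (3S,4R)-3-[(1S,2R,3Z)-2-acetoxy-1-{[tert-butyl(dimethyl)silyl]oxy}-3-({[tert-butyl(dimethyl)silyl]oxy}methyl)-7-methylocta-3,7-dien-1-yl]-4-[(4-methoxybenzyl)oxy]-2-methylidenehex-5-enoate | C=C[C@@H](OCc1ccc(OC)cc1)[C@H](C(=C)C(=O)OC)[C@H](O[Si](C)(C)C(C)(C)C)[C@H](OC(C)=O)/C(CO[Si](C)(C)C(C)(C)C)=C\CCC(C)=C | intermediate
22 | methyl 9-acetoxy-8,14-bis{[tert-butyl(dimethyl)silyl]oxy}-6-[(4-methoxybenzyl)oxy]germacra-1(10)Z,4Z,11(13)-trien-12-oate (C6–C9 as in 28) | COC(=O)C(=C)[C@H]1[C@H](OCc2ccc(OC)cc2)/C=C(C)\CC/C=C(CO[Si](C)(C)C(C)(C)C)\[C@@H](OC(C)=O)[C@H]1O[Si](C)(C)C(C)(C)C | intermediate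
23 | methyl 9-acetoxy-8,14-bis{[tert-butyl(dimethyl)silyl]oxy}-6-hydroxygermacra-1(10)Z,4Z,11(13)-trien-12-oate (C6–C9 as in 28) | COC(=O)C(=C)[C@H]1[C@H](O)/C=C(C)\CC/C=C(CO[Si](C)(C)C(C)(C)C)\[C@@H](OC(C)=O)[C@H]1O[Si](C)(C)C(C)(C)C | intermediate
24 | methyl 9-acetoxy-8,14-bis{[tert-butyl(dimethyl)silyl]oxy}-4,5-epoxy-6-hydroxygermacra-1(10)Z,11(13)-dien-12-oate (C4–C9 as in 28) | COC(=O)C(=C)[C@H]1[C@H](O)[C@@H]2O[C@]2(C)CC/C=C(CO[Si](C)(C)C(C)(C)C)\[C@@H](OC(C)=O)[C@H]1O[Si](C)(C)C(C)(C)C | intermediate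
25 | 9-acetoxy-8,14-bis{[tert-butyl(dimethyl)silyl]oxy}-4,5-epoxygermacra-1(10)Z,11(13)-dien-12,6-olide (C4–C9 as in 28) | CC(C)(C)[Si](C)(C)O[C@H]1[C@H]2C(=C)C(=O)O[C@@H]2[C@@H]2O[C@]2(C)CC/C=C(/CO[Si](C)(C)C(C)(C)C)[C@H]1OC(C)=O | intermediate
26 | 9-acetoxy-4,5-epoxy-8,14-dihydroxygermacra-1(10)Z,11(13)-dien-12,6-olide (C4–C9 as in 28) | O[C@H]1[C@H]2C(=C)C(=O)O[C@@H]2[C@@H]2O[C@]2(C)CC/C=C(/CO)[C@H]1OC(C)=O | intermediate
27 | 9-acetoxy-4,5-epoxy-8-hydroxy-14-oxogermacra-1(10)E,11(13)-dien-12,6-olide (C4–C9 as in 28) | O[C@H]1[C@H]2C(=C)C(=O)O[C@@H]2[C@@H]2O[C@]2(C)CC/C=C(/C=O)[C@H]1OC(C)=O | intermediate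
28 | (4R,5S,6S,7R,8S,9R)-9-acetoxy-4,5-epoxy-14-oxogermacra-1(10)E,11(13)-dien-12,6-olid-8-yl 2-methylprop-2-enoate | C=C(C)C(=O)O[C@H]1[C@H]2C(=C)C(=O)O[C@@H]2[C@@H]2O[C@]2(C)CC/C=C(/C=O)[C@H]1OC(C)=O | target

**Totals.** Total step count: 20. Longest linear sequence: 16 steps (steps 1–4, then 9–20).

**Steps most likely to fail and their fallbacks**

1. Step 14 (ring-closing metathesis). What may go wrong: intermolecular metathesis at the C5 vinyl group (oligomerisation) outruns closure of the flexible seco-ester, or the hindered 1,1-disubstituted C4 olefin is engaged so slowly that the catalyst decays. Fallback: close the ring on a conformationally restricted lactone instead. Setting out from 21, DDQ (CH2Cl2/pH 7 buffer) followed by camphorsulfonic acid (cat., CH2Cl2) would remove the PMB ether and lactonise to the trans-lactone diene F1, in which C5 and C8 are held on the butyrolactone as in the natural skeleton. Ring-closing metathesis (second-generation Hoveyda–Grubbs catalyst, PhMe, 80 °C, 1 mM) would then give the cyclodecadiene lactone F2. Because F2 has no directing hydroxyl, the oxirane would be installed in two operations: NBS in THF/H2O should give the bromohydrin F3 (bromonium on the outer face, water at the tertiary C4), and Ag2O in THF should close the epoxide with inversion at C5. This returns to the route at 25.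

2. Step 16 (directed epoxidation). What may go wrong: oxygen is delivered to the other olefin face because the ring holds H6 rather than O6 next to the olefin, giving the 5,6-threo epoxide, or the hydroxy ester lactonises first and the directing group is lost. Fallback: put the oxygen on the face opposite to that taken by an external electrophile, without any directing group. Setting out from 22, NBS in THF/H2O should give the bromohydrin F4 (C5–Br, C4–OH, anti), and Ag2O in THF should close it to the epoxide F5, the PMB ether of 24. DDQ (CH2Cl2/pH 7 buffer) then returns to the route at 24.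

3. Step 9 (indium Barbier allylation). What may go wrong: the allylindium loses its olefin geometry by metallotropic shift, or the loose transition state in water discriminates poorly between the faces of the two partners, so that mixtures of stereotriads result. Fallback: replace the organoindium generated in the flask by an isolable, configurationally stable allylboronate that reacts through a tight six-membered chair. Setting out from 7, Ac2O/DMAP/pyridine would give the acetate F6; copper-catalysed borylation with allylic transposition (bis(pinacolato)diboron, CuCl, LiCl, KOAc, DMF, rt) would give the allylboronate F7 (CH2B cis to C6). Thermal allylboration of 16 with F7 (PhMe, rt → 50 °C), followed by mild aqueous work-up with triethanolamine, returns to the route at 17.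

**Further compounds**

F1 | step 14 | (4S,5R)-4-[(1S,2R,3Z)-2-acetoxy-1-{[tert-butyl(dimethyl)silyl]oxy}-3-({[tert-butyl(dimethyl)silyl]oxy}methyl)-7-methylocta-3,7-dien-1-yl]-5-ethenyl-3-methylideneoxolan-2-one (C6–C9 as in 28) | CC(C)(C)[Si](C)(C)O[C@@H]([C@H]1C(=C)C(=O)O[C@@H]1C=C)[C@H](OC(C)=O)/C(CO[Si](C)(C)C(C)(C)C)=C\CCC(C)=C
F2 | step 14 | 9-acetoxy-8,14-bis{[tert-butyl(dimethyl)silyl]oxy}germacra-1(10)Z,4Z,11(13)-trien-12,6-olide (C6–C9 as in 28) | CC(C)(C)[Si](C)(C)O[C@H]1[C@H]2C(=C)C(=O)O[C@@H]2/C=C(C)\CC/C=C(/CO[Si](C)(C)C(C)(C)C)[C@H]1OC(C)=O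
F3 | step 14 | 9-acetoxy-5-bromo-8,14-bis{[tert-butyl(dimethyl)silyl]oxy}-4-hydroxygermacra-1(10)Z,11(13)-dien-12,6-olide (Br and OH anti) | CC(C)(C)[Si](C)(C)O[C@H]1[C@H]2C(=C)C(=O)O[C@@H]2[C@@H](Br)[C@](C)(O)CC/C=C(/CO[Si](C)(C)C(C)(C)C)[C@H]1OC(C)=O
F4 | step 16 | methyl 9-acetoxy-5-bromo-8,14-bis{[tert-butyl(dimethyl)silyl]oxy}-4-hydroxy-6-[(4-methoxybenzyl)oxy]germacra-1(10)Z,11(13)-dien-12-oate (Br and OH anti) | COC(=O)C(=C)[C@H]1[C@H](OCc2ccc(OC)cc2)[C@@H](Br)[C@](C)(O)CC/C=C(CO[Si](C)(C)C(C)(C)C)\[C@@H](OC(C)=O)[C@H]1O[Si](C)(C)C(C)(C)C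
F5 | step 16 | methyl 9-acetoxy-8,14-bis{[tert-butyl(dimethyl)silyl]oxy}-4,5-epoxy-6-[(4-methoxybenzyl)oxy]germacra-1(10)Z,11(13)-dien-12-oate (C4–C9 as in 28) | COC(=O)C(=C)[C@H]1[C@H](OCc2ccc(OC)cc2)[C@@H]2O[C@]2(C)CC/C=C(CO[Si](C)(C)C(C)(C)C)\[C@@H](OC(C)=O)[C@H]1O[Si](C)(C)C(C)(C)C
F6 | step 9 | methyl (4R)-3-acetoxy-4-[(4-methoxybenzyl)oxy]-2-methylidenehex-5-enoate (C3 epimers) | C=C(C(=O)OC)C(OC(C)=O)[C@H](OCc1ccc(OC)cc1)C=C
F7 | step 9 | methyl (2E,4R)-4-[(4-methoxybenzyl)oxy]-2-[(4,4,5,5-tetramethyl-1,3,2-dioxaborolan-2-yl)methyl]hexa-2,5-dienoate | CC1(C)OB(C/C(C(=O)OC)=C\[C@H](OCc2ccc(OC)cc2)C=C)OC1(C)C
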